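**Plan**
Retrosynthesis: after removal of four silyl groups, the first cut is C1′–C1, the bond from the side-chain carbinol carbon to the quaternary oxirane carbon of the 7-oxabicyclo[4.1.0]hept-3-ene. This gives a (2′Z,4′E)-dienal and a C1 carbanion of the finished, protected bicycle.
The dienal is cut at C3′–C4′ (Suzuki coupling), at C4′=C5′ (Takai–Utimoto olefination) and at the C1″–C6″ ring bond (epoxide–alkene cyclisation of epoxygeranyl acetate). The bicycle is cut at C3=C4 (ring-closing metathesis), at O7 (epoxidation), at C1–Sn (hydrostannation) and at both alkyne–carbinol bonds.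
Forward: the cyclohexenol ring is made first and the chain is grown to the dienal. Separately, an acyclic dienyne diol is built, stannylated, epoxidised and closed to the bicycle. Union and global desilylation follow.
Enabling feature: C1 is a fusion atom shared by the oxirane (C1–C6–O7) and the six-membered ring. A carbanion there is pyramidal, cannot invert, and cannot expel the C2 oxygen, because that would need a double bond at the oxirane ring fusion. The finished epoxide can therefore act as the nucleophile, and no oxidant ever meets the doubly allylic C1′ carbinol or the diene.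
Stereochemistry: Shi epoxidation sets C5″, and the chair cyclisation relays it to C1″. Two ligand-controlled zinc alkynylations set C5 and C2. An A(1,3)-controlled, hydroxyl-directed epoxidation sets C1 and C6. The union keeps C1 by retention and sets C1′ through a lithium-bridged, sterically biased addition. Alkene geometry comes from trans-hydroalumination (2′Z), Takai–Utimoto olefination (4′E) and syn-hydrostannation.

Key step: step 20

Assumption: the facial sense of the zinc–ProPhenol alkynylations is taken to be that of related published alkynylations; should it be the reverse, the ligand antipodes of steps 12 and 15 are exchanged.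

Step 1
Reactants: 1 geranyl acetate
Product: 2 (2E)-5-[(2R)-3,3-dimethyloxiran-2-yl]-3-methylpent-2-en-1-yl acetate
Conditions: D-fructose-derived ketone catalyst (30 mol %), Oxone (KHSO5), K2CO3, Bu4NHSO4 (cat.), Na2B4O7 buffer, MeCN–CH2(OMe)2–H2O, 0 °C
Reagents that add atoms: potassium peroxymonosulfate [K+].[O-]S(=O)(=O)OO
Why: Shi asymmetric epoxidation: the chiral dioxirane reacts only with the electron-rich 6,7-alkene because the 2,3-alkene is deactivated by the allylic acetate, and the spiro transition state of the D-fructose-derived catalyst should deliver oxygen to the face that makes the oxirane CH carbon R.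

Step 2
Reactants: 2 (R)-6,7-epoxygeranyl acetate
Product: 3 [(1S,5R)-5-hydroxy-2,6,6-trimethylcyclohex-2-en-1-yl]methyl acetate (OH and CH2OAc cis)
Conditions: ZrCl4 (20 mol %), CH2Cl2, 0 °C
Reagents that add atoms: none
Why: Lewis-acid-promoted biomimetic epoxide–alkene (cation–olefin) cyclisation: the E-2,3-alkene opens the activated oxirane at its tertiary carbon through a chair in which the C–O bond and the CH2OAc group both become equatorial, so that the retained R carbinol centre fixes the new ring stereocentre as S (cis), and loss of a ring CH2 proton from the tertiary cation should give the endocyclic trisubstituted alkene.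

Step 3
Reactants: 3 hydroxy acetate
Product: 4 [(1S,5R)-2,6,6-trimethyl-5-(triethylsilyloxy)cyclohex-2-en-1-yl]methyl acetate
Conditions: TESOTf, 2,6-lutidine, CH2Cl2, 0 °C
Reagents that add atoms: triethylsilyl triflate CC[Si](CC)(CC)OS(=O)(=O)C(F)(F)F
Why: Silyl ether formation with a silyl triflate, which is reactive enough for the hindered neopentyl-type secondary alcohol, while the small triethylsilyl group is chosen so that it can leave under mild fluoride conditions at the end.

Step 4
Reactants: 4 silyl ether acetate
Product: 5 [(1S,5R)-2,6,6-trimethyl-5-(triethylsilyloxy)cyclohex-2-en-1-yl]methanol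
Conditions: K2CO3 (cat.), MeOH, rt
Reagents that add atoms: none
Why: Base-catalysed transesterification (acetate methanolysis) frees the primary alcohol and leaves the silyl ether, the alkene and both stereocentres untouched.

Step 5
Reactants: 5 primary alcohol
Product: 6 (1S,5R)-2,6,6-trimethyl-5-(triethylsilyloxy)cyclohex-2-ene-1-carbaldehyde
Conditions: Dess–Martin periodinane, CH2Cl2, 0 °C to rt
Reagents that add atoms: none
Why: Dess–Martin oxidation works under neutral, non-enolising conditions, so that the aldehyde should form without epimerisation at C1 and without migration of the β,γ-alkene into conjugation.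

Step 6
Reactants: 6 aldehyde; 7 2-(dichloromethyl)-4,4,5,5-tetramethyl-1,3,2-dioxaborolane
Product: 8 2-{(E)-2-[(1S,5R)-2,6,6-trimethyl-5-(triethylsilyloxy)cyclohex-2-en-1-yl]ethenyl}-4,4,5,5-tetramethyl-1,3,2-dioxaborolane
Conditions: CrCl2, LiI, THF, rt
Reagents that add atoms: none
Why: Takai–Utimoto olefination in its boron variant: the geminal dichromium reagent made from 7 adds to the aldehyde and eliminates to the E-alkenylboronate, and the non-basic medium spares the epimerisable α-stereocentre.

Step 7
Reactants: 9 but-2-yn-1-ol
Product: 10 (Z)-3-iodobut-2-en-1-ol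
Conditions: NaAlH2(OCH2CH2OMe)2, THF, 0 °C to rt; then I2, −78 °C
Reagents that add atoms: iodine [I][I]
Why: Hydroxyl-directed trans-hydroalumination of a propargylic alcohol places aluminium on C3 in a five-membered alkoxyaluminate, and iodinolysis with retention gives the Z-iodide only.

Step 8
Reactants: 8 E-alkenylboronate; 10 Z-iodide
Product: 11 (2Z,4E)-3-methyl-5-[(1S,5R)-2,6,6-trimethyl-5-(triethylsilyloxy)cyclohex-2-en-1-yl]penta-2,4-dien-1-ol
Conditions: PdCl2(dppf) (5 mol %), K3PO4, THF–H2O, rt
Reagents that add atoms: none
Why: Suzuki–Miyaura alkenyl–alkenyl coupling proceeds with retention of configuration in both partners and thus joins the E-boronate and the Z-iodide to the (2Z,4E)-diene at room temperature.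

Step 9
Reactants: 11 dienol
Product: 12 (2Z,4E)-3-methyl-5-[(1S,5R)-2,6,6-trimethyl-5-(triethylsilyloxy)cyclohex-2-en-1-yl]penta-2,4-dienal
Conditions: MnO2, CH2Cl2, rt, dark
Reagents that add atoms: none
Why: Allylic alcohol oxidation with MnO2 is neutral and heterogeneous, which should keep the 2Z geometry of the enal when light and long contact times are avoided.

Step 10
Reactants: 13 2-methylidenepropane-1,3-diol
Product: 14 2-{[(tert-butyldimethylsilyl)oxy]methyl}prop-2-en-1-ol
Conditions: NaH (1 equiv), TBSCl (1 equiv), THF, 0 °C to rt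
Reagents that add atoms: tert-butyldimethylsilyl chloride CC(C)(C)[Si](C)(C)Cl
Why: Monosilylation of a symmetrical diol through its monosodium alkoxide, whose low solubility limits the second silylation.

Step 11
Reactants: 14 monosilyl ether
Product: 15 2-{[(tert-butyldimethylsilyl)oxy]methyl}prop-2-enal
Conditions: MnO2, CH2Cl2, rt
Reagents that add atoms: none
Why: Allylic alcohol oxidation with MnO2 gives the 2-substituted acrolein without touching the silyl ether.

Step 12
Reactants: 15 enal; 16 ethynyl(trimethyl)silane
Product: 17 (3R)-4-{[(tert-butyldimethylsilyl)oxy]methyl}-1-(trimethylsilyl)pent-4-en-1-yn-3-ol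
Conditions: Me2Zn, (S,S)-ProPhenol (10 mol %), Ph3PO (20 mol %), toluene, 0 °C; aq NH4Cl
Reagents that add atoms: none
Why: Catalytic asymmetric alkynylation of an aldehyde with a dinuclear zinc–ProPhenol complex: the alkynylzinc and the enal are bound to the two zinc atoms of one chiral pocket, so that the ligand alone sets the carbinol centre (later C5) as R.

Step 13
Reactants: 17 propargylic alcohol
Product: 18 tert-butyldimethylsilyl ether of 17 (3R)
Conditions: TBSCl, imidazole, DMF, rt
Reagents that add atoms: tert-butyldimethylsilyl chloride CC(C)(C)[Si](C)(C)Cl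
Why: Standard silyl ether formation protects the carbinol and makes this terminus of the alkyne the bulkier one for step 16.

Step 14
Reactants: 18 alkynylsilane
Product: 19 (3S)-3-[(tert-butyldimethylsilyl)oxy]-4-{[(tert-butyldimethylsilyl)oxy]methyl}pent-4-en-1-yne (same spatial arrangement, descriptor changed by priority)
Conditions: K2CO3 (cat.), MeOH, rt
Reagents that add atoms: none
Why: Base-catalysed protiodesilylation of the alkynylsilane in methanol removes only the C-bound trimethylsilyl group, the O-silyl ethers being stable to carbonate.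

Step 15
Reactants: 19 terminal alkyne; 20 acrolein
Product: 21 (3S,6S)-6-[(tert-butyldimethylsilyl)oxy]-7-{[(tert-butyldimethylsilyl)oxy]methyl}octa-1,7-dien-4-yn-3-ol
Conditions: Me2Zn, (R,R)-ProPhenol (20 mol %), Ph3PO (40 mol %), toluene, 0 °C; aq NH4Cl
Reagents that add atoms: none
Why: Second zinc–ProPhenol alkynylation, now with the antipodal ligand because the two carbinol carbons of the later ring are pseudo-enantiomeric, so that catalyst control sets the new centre (later C2) as S independently of the remote centre.

Step 16
Reactants: 21 dienyne alcohol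
Product: 22 (3S,4E,6S)-6-[(tert-butyldimethylsilyl)oxy]-7-{[(tert-butyldimethylsilyl)oxy]methyl}-4-(tributylstannyl)octa-1,4,7-trien-3-ol
Conditions: Bu3SnH, PdCl2(PPh3)2 (3 mol %), THF, 0 °C
Reagents that add atoms: tributyltin hydride CCCC[SnH](CCCC)CCCC
Why: Palladium-catalysed hydrostannation is a syn addition, which puts the two carbinol-bearing chains cis on the new alkene as the ring needs, and tin should go to the alkyne carbon next to the free hydroxyl group, away from the branched and silylated terminus.

Step 17
Reactants: 22 stannyl triene alcohol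
Product: 23 (1S)-1-[(2S,3S)-3-{(1R)-1-[(tert-butyldimethylsilyl)oxy]-2-{[(tert-butyldimethylsilyl)oxy]methyl}prop-2-en-1-yl}-2-(tributylstannyl)oxiran-2-yl]prop-2-en-1-ol
Conditions: mCPBA, Na2HPO4, CH2Cl2, −20 to 0 °C
Reagents that add atoms: 3-chloroperoxybenzoic acid OOC(=O)c1cccc(Cl)c1
Why: Hydroxyl-directed peracid epoxidation under A(1,3) control: on the cis-disubstituted skeleton both allylic carbons turn their H atoms inward, which places both oxygens on one face and both alkenyl groups on the other, and the hydrogen-bonded peracid attacks the oxygen-bearing face of the most substituted alkene, setting C1 and C6 so that O7 ends anti to both oxygens once the ring is closed.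

Step 18
Reactants: 23 epoxy alcohol
Product: 24 tert-butyldimethylsilyl ether of 23
Conditions: TBSOTf, 2,6-lutidine, CH2Cl2, −78 °C
Reagents that add atoms: tert-butyldimethylsilyl triflate CC(C)(C)[Si](C)(C)OS(=O)(=O)C(F)(F)F
Why: Silyl triflate silylation at low temperature protects the hindered carbinol next to the stannylated oxirane carbon before any organolithium is used, and the hindered pyridine base keeps the medium free of acid.

Step 19
Reactants: 24 epoxy diene
Product: 25 tributyl[(1R,2S,5R,6S)-2,5-bis[(tert-butyldimethylsilyl)oxy]-4-{[(tert-butyldimethylsilyl)oxy]methyl}-7-oxabicyclo[4.1.0]hept-3-en-1-yl]stannane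
Conditions: second-generation Hoveyda–Grubbs catalyst (10 mol %), toluene, high dilution, 70 °C
Reagents that add atoms: none
Why: Ring-closing metathesis: the cis-oxirane holds the vinyl and the 1,1-disubstituted alkene close together, a six-membered trisubstituted cycloalkene is formed with loss of ethene, and no stereocentre is touched.

Step 20
Reactants: 25 bicyclic epoxystannane; 12 (2Z,4E)-dienal
Product: 27 (S)-C1′ carbinol as the 2,5-bis-TBS 4-CH2OTBS 5″-TES ether of the target, via oxiranyllithium 26 (not isolated)
Conditions: 25, n-BuLi (1.0 equiv), THF, −95 °C, 10 min; then 12, −95 to −78 °C; aq NH4Cl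
Reagents that add atoms: none
Why: Tin–lithium exchange at −95 °C turns the C1–Sn bond of 25 into the non-stabilised oxiranyllithium 26 with retention, and 26 adds 1,2 to the carbonyl carbon of enal 12 faster than it decays by α-elimination; the closest known reaction type is the trapping of α-lithiated epoxides, made from α,β-epoxystannanes, with aldehydes. No ring is closed in this step. The quaternary centre C1 is controlled by the bicycle itself, because C1 is a fusion atom of the oxirane and the six-membered ring, so that the carbanion is pyramidal, cannot invert (a trans-fused 7-oxabicyclo[4.1.0]heptene is out of reach) and must bond on the face that tin left, anti to O7. The carbinol centre C1′ is controlled by the three unlike sectors around C1: in the favoured lithium-bridged transition state the formyl H points under the ring between C2 and C6, the dienyl residue lies beside the small C6–H and away from the C2 silyloxy group, and the carbonyl oxygen sits between O7 and the C2 oxygen where lithium is held, which leads to S. The step needs exchange rather than deprotonation, 1,2- rather than 1,4-addition and survival of a carbanion next to a leaving group, and these are secured by the fast attack of butyllithium at tin, by the hard lithium nucleophile and by the fact that β-elimination of the C2 silyloxy group would put a double bond at the oxirane ring fusion. The 2′Z alkene of 12 should survive because neither acid nor a reversible conjugate addition operates at this temperature.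

Step 21
Reactants: 27 tetrasilyl ether
Product: 28 target, (1R,2S,5R,6S)-1-{(1S,2Z,4E)-1-hydroxy-5-[(1S,5R)-5-hydroxy-2,6,6-trimethylcyclohex-2-en-1-yl]-3-methylpenta-2,4-dien-1-yl}-4-(hydroxymethyl)-7-oxabicyclo[4.1.0]hept-3-ene-2,5-diol
Conditions: HF·pyridine, pyridine, THF, 0 °C to rt
Reagents that add atoms: none
Why: Fluoride-mediated cleavage of all four silyl ethers under pyridine-buffered, nearly neutral conditions avoids both alkoxide-induced epoxide migration (Payne rearrangement) and acid ionisation of the dienylic carbinol.

**Compound list**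
1 | geranyl acetate | CC(C)=CCC/C(C)=C/COC(C)=O | starting material
2 | (2E)-5-[(2R)-3,3-dimethyloxiran-2-yl]-3-methylpent-2-en-1-yl acetate | CC(=O)OC/C=C(\C)CC[C@H]1OC1(C)C | intermediate
3 | [(1S,5R)-5-hydroxy-2,6,6-trimethylcyclohex-2-en-1-yl]methyl acetate | CC1=CC[C@@H](O)C(C)(C)[C@H]1COC(C)=O | intermediate
4 | [(1S,5R)-2,6,6-trimethyl-5-(triethylsilyloxy)cyclohex-2-en-1-yl]methyl acetate | CC1=CC[C@@H](O[Si](CC)(CC)CC)C(C)(C)[C@H]1COC(C)=O | intermediate
5 | [(1S,5R)-2,6,6-trimethyl-5-(triethylsilyloxy)cyclohex-2-en-1-yl]methanol | CC1=CC[C@@H](O[Si](CC)(CC)CC)C(C)(C)[C@H]1CO | intermediate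
6 | (1S,5R)-2,6,6-trimethyl-5-(triethylsilyloxy)cyclohex-2-ene-1-carbaldehyde | CC1=CC[C@@H](O[Si](CC)(CC)CC)C(C)(C)[C@H]1C=O | intermediate
7 | 2-(dichloromethyl)-4,4,5,5-tetramethyl-1,3,2-dioxaborolane | ClC(Cl)B1OC(C)(C)C(C)(C)O1 | starting material
8 | (E)-alkenyl pinacol boronate of the (1S,5R)-silyloxycyclohexenyl unit | CC1=CC[C@@H](O[Si](CC)(CC)CC)C(C)(C)[C@H]1/C=C/B1OC(C)(C)C(C)(C)O1 | intermediate
9 | but-2-yn-1-ol | CC#CCO | starting material
10 | (Z)-3-iodobut-2-en-1-ol | C/C(I)=C/CO | intermediate
11 | (2Z,4E)-3-methyl-5-[(1S,5R)-2,6,6-trimethyl-5-(triethylsilyloxy)cyclohex-2-en-1-yl]penta-2,4-dien-1-ol | CC1=CC[C@@H](O[Si](CC)(CC)CC)C(C)(C)[C@H]1/C=C/C(C)=C\CO | intermediate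
12 | (2Z,4E)-3-methyl-5-[(1S,5R)-2,6,6-trimethyl-5-(triethylsilyloxy)cyclohex-2-en-1-yl]penta-2,4-dienal | CC1=CC[C@@H](O[Si](CC)(CC)CC)C(C)(C)[C@H]1/C=C/C(C)=C\C=O | intermediate
13 | 2-methylidenepropane-1,3-diol | C=C(CO)CO | starting material
14 | 2-{[(tert-butyldimethylsilyl)oxy]methyl}prop-2-en-1-ol | C=C(CO)CO[Si](C)(C)C(C)(C)C | intermediate
15 | 2-{[(tert-butyldimethylsilyl)oxy]methyl}prop-2-enal | C=C(C=O)CO[Si](C)(C)C(C)(C)C | intermediate
16 | ethynyl(trimethyl)silane | C#C[Si](C)(C)C | starting material
17 | (3R)-4-{[(tert-butyldimethylsilyl)oxy]methyl}-1-(trimethylsilyl)pent-4-en-1-yn-3-ol | C[Si](C)(C)C#C[C@H](O)C(=C)CO[Si](C)(C)C(C)(C)C | intermediate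
18 | tert-butyldimethylsilyl ether of 17 (3R) | C[Si](C)(C)C#C[C@H](O[Si](C)(C)C(C)(C)C)C(=C)CO[Si](C)(C)C(C)(C)C | intermediate
19 | (3S)-3-[(tert-butyldimethylsilyl)oxy]-4-{[(tert-butyldimethylsilyl)oxy]methyl}pent-4-en-1-yne | C#C[C@H](O[Si](C)(C)C(C)(C)C)C(=C)CO[Si](C)(C)C(C)(C)C | intermediate
20 | acrolein | C=CC=O | starting material
21 | (3S,6S)-6-[(tert-butyldimethylsilyl)oxy]-7-{[(tert-butyldimethylsilyl)oxy]methyl}octa-1,7-dien-4-yn-3-ol | C=C[C@H](O)C#C[C@H](O[Si](C)(C)C(C)(C)C)C(=C)CO[Si](C)(C)C(C)(C)C | intermediate
22 | (3S,4E,6S)-4-(tributylstannyl) triene alcohol (carbinol chains cis on the alkene) | C=C[C@H](O)/C(=C\[C@H](O[Si](C)(C)C(C)(C)C)C(=C)CO[Si](C)(C)C(C)(C)C)[Sn](CCCC)(CCCC)CCCC | intermediate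
23 | (1S)-1-[(2S,3S)-3-{(1R)-silyloxyalkenyl}-2-(tributylstannyl)oxiran-2-yl]prop-2-en-1-ol | CCCC[Sn](CCCC)(CCCC)[C@@]1(O[C@H]1[C@H](O[Si](C)(C)C(C)(C)C)C(=C)CO[Si](C)(C)C(C)(C)C)[C@@H](O)C=C | intermediate
24 | tert-butyldimethylsilyl ether of 23 | CCCC[Sn](CCCC)(CCCC)[C@@]1(O[C@H]1[C@H](O[Si](C)(C)C(C)(C)C)C(=C)CO[Si](C)(C)C(C)(C)C)[C@@H](O[Si](C)(C)C(C)(C)C)C=C | intermediate
25 | tributyl[(1R,2S,5R,6S)-2,5-bis(TBSO)-4-(TBSOCH2)-7-oxabicyclo[4.1.0]hept-3-en-1-yl]stannane (O7 anti to both silyloxy groups) | CCCC[Sn](CCCC)(CCCC)[C@]12O[C@H]1[C@H](O[Si](C)(C)C(C)(C)C)C(CO[Si](C)(C)C(C)(C)C)=C[C@@H]2O[Si](C)(C)C(C)(C)C | intermediate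
26 | oxiranyllithium from 25 (lithium in the place of tin, retention) | [Li][C@]12O[C@H]1[C@H](O[Si](C)(C)C(C)(C)C)C(CO[Si](C)(C)C(C)(C)C)=C[C@@H]2O[Si](C)(C)C(C)(C)C | intermediate
27 | tetrasilyl ether of the target with free (S)-C1′ hydroxyl | CC1=CC[C@@H](O[Si](CC)(CC)CC)C(C)(C)[C@H]1/C=C/C(C)=C\[C@H](O)[C@]12O[C@H]1[C@H](O[Si](C)(C)C(C)(C)C)C(CO[Si](C)(C)C(C)(C)C)=C[C@@H]2O[Si](C)(C)C(C)(C)C | intermediate
28 | CNP0389279.1 | CC1=CC[C@@H](O)C(C)(C)[C@H]1/C=C/C(C)=C\[C@H](O)[C@]12O[C@H]1[C@H](O)C(CO)=C[C@@H]2O | target

Total step count: 21. Longest linear sequence: 12 steps (13 to 28, steps 10 to 21).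

**Steps most likely to fail**

Step 20. The lithiated oxirane may decay before capture, by α-elimination or by silyl migration from the C5 oxygen to carbon. Above all, the two faces of the aldehyde may be poorly discriminated. The fallback sets C1′ by reduction instead of by addition. It sets out from 27, taken as its mixture of C1′ epimers. Dess–Martin oxidation gives the C1′ ketone, epoxy dienone F1. Reduction under non-chelating Luche conditions (NaBH4, CeCl3, MeOH, −78 °C) should follow the polar Felkin–Anh model, with the C1–O7 bond perpendicular to the carbonyl group and the hydride passing the C6–H side. This should give the S carbinol, so the route is rejoined at 27.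

Step 16. Tin may be delivered to the wrong alkyne carbon, because both termini carry an oxygenated carbon. The fallback polarises the alkyne with a carbonyl group. It sets out from 19 and bypasses step 15. Lithiation with n-BuLi and formylation with DMF give the acetylenic aldehyde F2. Hydrostannation with Bu3SnH and Pd(PPh3)4 places tin next to the carbonyl carbon by syn addition and gives the α-stannyl enal F3. Catalytic asymmetric vinylation follows, with divinylzinc and 3-exo-morpholinoisoborneol, the ligand antipode being chosen for the S carbinol. This comes back to the route at 22.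

Step 19. The metathesis may not turn over, because both alkenes of 24 sit next to silyloxy-bearing carbons and one is 1,1-disubstituted. Ruthenium hydrides may also move the alkenes. The fallback closes the ring before the epoxidation, so that a flatter triene is cyclised and the oxirane face is then fixed by the ring instead of by acyclic conformation. It sets out from 22. TBSOTf and 2,6-lutidine give the tris-silyl ether F4, and ring-closing metathesis gives the cis-3,6-bis(silyloxy)cyclohexa-1,4-dienylstannane F5. Buffered mCPBA should attack the more electron-rich stannyl alkene, since the other alkene carries three allylic C–O bonds, and should do so from the face opposite to the two silyloxy groups. This comes back to the route at 25.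

**Further compounds**
F1 | step 20 | C1′ ketone of 27 (epoxy dienone) | CC1=CC[C@@H](O[Si](CC)(CC)CC)C(C)(C)[C@H]1/C=C/C(C)=C\C(=O)[C@]12O[C@H]1[C@H](O[Si](C)(C)C(C)(C)C)C(CO[Si](C)(C)C(C)(C)C)=C[C@@H]2O[Si](C)(C)C(C)(C)C
F2 | step 16 | (4S)-4-[(tert-butyldimethylsilyl)oxy]-5-{[(tert-butyldimethylsilyl)oxy]methyl}hex-5-en-2-ynal | O=CC#C[C@H](O[Si](C)(C)C(C)(C)C)C(=C)CO[Si](C)(C)C(C)(C)C
F3 | step 16 | (2E,4S)-4-[(tert-butyldimethylsilyl)oxy]-5-{[(tert-butyldimethylsilyl)oxy]methyl}-2-(tributylstannyl)hexa-2,5-dienal | O=C/C(=C\[C@H](O[Si](C)(C)C(C)(C)C)C(=C)CO[Si](C)(C)C(C)(C)C)[Sn](CCCC)(CCCC)CCCC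
F4 | step 19 | tert-butyldimethylsilyl ether of 22 | C=C[C@H](O[Si](C)(C)C(C)(C)C)/C(=C\[C@H](O[Si](C)(C)C(C)(C)C)C(=C)CO[Si](C)(C)C(C)(C)C)[Sn](CCCC)(CCCC)CCCC
F5 | step 19 | tributyl[cis-3,6-bis(TBSO)-4-(TBSOCH2)cyclohexa-1,4-dien-1-yl]stannane | CCCC[Sn](CCCC)(CCCC)C1=C[C@H](O[Si](C)(C)C(C)(C)C)C(CO[Si](C)(C)C(C)(C)C)=C[C@@H]1O[Si](C)(C)C(C)(C)C
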